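Numbering: unit 1 is the flavone without OMe (O1–C8a, ring B C1'–C6'); unit 2 is the 8-aryl flavone (double primes, ring B triple primes). The route rests on ring B of unit 1, a phenol with O on C4', the C8'' aryl on the neighbouring C3', and chromone C2 on C1', para to C4'. A 2-siloxy-3-arylbutadiene/acceptor-alkyne adduct shows this pattern after loss of H2.
Disconnection 1: C5'–C6' and C1'–C2' are cut, giving diene 14 (C2'–C5' already attached to C8'') and 2-ethynylchromone 20 (C1', C6'). The crowded C3'–C8'' bond therefore never has to be made by biaryl coupling.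
Disconnection 2: 14 comes from 8-allylflavone 10 by Wacker oxidation, α-methylenation and enol silylation. The allyl group is placed at the acetophenone stage by an ortho-Claisen shift that has only one free ortho carbon, the future C8''.
Disconnection 3: 20 comes from chromone-2-carboxylate 17 (ester to CH2OH to CHO to C≡CH). Both halves start from the same acetophenone 2.
Ring order: ring C of unit 2 (step 7) and ring C of unit 1 (step 11) close in parallel branches. Ring B of unit 1 closes last (step 15) and is aromatised in step 16. Both rings A and ring B of unit 2 are purchased.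

Key step: step 15

Remark: the target has no stereocentre and its C3'–C8'' axis is drawn without configuration, so the axis is taken as needing no control.
Abbreviation in names: U2 = 5,7-bis(benzyloxy)-2-[4-(benzyloxy)-3-methoxyphenyl]-4-oxo-4H-chromen-8-yl (protected unit 2 bonded through C8'').

Step 1
Reactants: 1 2',4',6'-trihydroxyacetophenone
Product: 2 2-hydroxy-4,6-bis(benzyloxy)acetophenone
Conditions: BnBr (2.1 equiv), K2CO3, DMF, rt → 60 °C
Reagents that add atoms: benzyl bromide, BrCc1ccccc1
Why: Williamson ether synthesis; the 4-OH and one of the two equivalent ortho OH groups are alkylated, while the last ortho OH is held in a hydrogen bond to the acetyl oxygen and is spared by two equivalents of halide.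

Step 2
Reactants: 2 2-hydroxy-4,6-bis(benzyloxy)acetophenone; 3 allyl bromide
Product: 4 2-(allyloxy)-4,6-bis(benzyloxy)acetophenone
Conditions: K2CO3, DMF, 60 °C
Reagents that add atoms: none
Why: Williamson ether synthesis; excess reactive halide in warm DMF should overcome the chelation of the remaining phenol.

Step 3
Reactants: 4 2-(allyloxy)-4,6-bis(benzyloxy)acetophenone
Product: 5 3-allyl-2-hydroxy-4,6-bis(benzyloxy)acetophenone
Conditions: N,N-diethylaniline, 195 °C, Ar
Reagents that add atoms: none
Why: Aromatic ortho-Claisen rearrangement ([3,3] shift, then tautomerisation); only C3 of the two ortho carbons bears hydrogen (the other carries the acetyl group), so the allyl group lands on the future C8'' and the phenol needed for ring closure is released at the same time.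

Step 4
Reactants: 6 vanillic acid
Product: 7 4-(benzyloxy)-3-methoxybenzoic acid
Conditions: BnBr, NaOH (aq), EtOH, reflux; then HCl (aq)
Reagents that add atoms: benzyl bromide, BrCc1ccccc1
Why: Williamson ether synthesis on the phenoxide–carboxylate dianion; any benzyl ester that forms is saponified by the excess hydroxide before acidification.

Step 5
Reactants: 7 4-(benzyloxy)-3-methoxybenzoic acid
Product: 8 4-(benzyloxy)-3-methoxybenzoyl chloride
Conditions: (COCl)2, DMF (cat.), CH2Cl2, 0 °C → rt; concentrate, use crude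
Reagents that add atoms: oxalyl chloride, O=C(Cl)C(=O)Cl
Why: Acid chloride formation under Vilsmeier-type catalysis; the aryl benzyl and methyl ethers are inert.

Step 6
Reactants: 5 3-allyl-2-hydroxy-4,6-bis(benzyloxy)acetophenone; 8 4-(benzyloxy)-3-methoxybenzoyl chloride
Product: 9 1-[3-allyl-4,6-bis(benzyloxy)-2-hydroxyphenyl]-3-[4-(benzyloxy)-3-methoxyphenyl]propane-1,3-dione
Conditions: LiN(SiMe3)2 (3.2 equiv), THF, −78 → −10 °C; then 8, −78 °C → rt; HCl (aq) work-up
Reagents that add atoms: none
Why: Crossed Claisen-type C-acylation of the phenoxide–enolate dianion (the direct variant of the Baker–Venkataraman route); any O-acylated material should be carried to the same diketone by the excess base.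

Step 7
Reactants: 9 the 1,3-diketone
Product: 10 8-allyl-5,7-bis(benzyloxy)-2-[4-(benzyloxy)-3-methoxyphenyl]-4H-chromen-4-one
Conditions: NaOAc, AcOH, 110 °C
Reagents that add atoms: none
Why: Cyclodehydration of an o-hydroxyaryl 1,3-diketone (last stage of the Baker–Venkataraman flavone synthesis) closes ring C of unit 2; only one phenol is free, so the allyl group must sit on C8'', and the buffered acid spares the benzyl ethers and the alkene.

Step 8
Reactants: 10 the 8-allylflavone
Product: 11 5,7-bis(benzyloxy)-2-[4-(benzyloxy)-3-methoxyphenyl]-8-(2-oxopropyl)-4H-chromen-4-one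
Conditions: PdCl2 (10 mol %), CuCl (co-catalyst, 50 mol %), O2 (1 atm), DMF–H2O 7:1, rt
Reagents that add atoms: water, O
Why: Tsuji–Wacker oxidation; Markovnikov hydroxypalladation of the terminal alkene by divalent palladium and β-hydride elimination give the methyl ketone, while the substituted, electron-poor pyranone double bond does not bind the metal.

Step 9
Reactants: 11 the 8-(2-oxopropyl)flavone
Product: 13 5,7-bis(benzyloxy)-2-[4-(benzyloxy)-3-methoxyphenyl]-8-(3-oxobut-1-en-2-yl)-4H-chromen-4-one, via Mannich base 12 (not isolated)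
Conditions: (CH2O)n, i-Pr2NH·CF3CO2H (1 equiv), CF3CO2H (10 mol %), THF, reflux
Reagents that add atoms: formaldehyde (as paraformaldehyde), C=O; diisopropylammonium trifluoroacetate, CC(C)[NH2+]C(C)C.[O-]C(=O)C(F)(F)F (its atoms appear only in 12)
Why: Mannich aminomethylation followed by β-elimination of the amine in the flask (direct α-methylenation); enolisation runs toward the benzylic CH2, the more acidic and more substituted α-carbon, and that carbon has no hydrogen left after one methylenation.

Step 10
Reactants: 13 the α-aryl enone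
Product: 14 8-[3-(tert-butyldimethylsiloxy)buta-1,3-dien-2-yl]-5,7-bis(benzyloxy)-2-[4-(benzyloxy)-3-methoxyphenyl]-4H-chromen-4-one
Conditions: TBSOTf, Et3N, CH2Cl2, 0 °C; Et3N-deactivated silica
Reagents that add atoms: tert-butyldimethylsilyl triflate, CC(C)(C)[Si](C)(C)OS(=O)(=O)C(F)(F)F
Why: Soft enolisation with O-silylation, the standard route from methyl vinyl ketones to 2-siloxydienes; the methyl group is the only enolisable position of 13, so a single diene should form.

Step 11
Reactants: 2 2-hydroxy-4,6-bis(benzyloxy)acetophenone; 15 diethyl oxalate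
Product: 17 ethyl 5,7-bis(benzyloxy)-4-oxo-4H-chromene-2-carboxylate, via diketo ester 16 (not isolated)
Conditions: NaOEt, EtOH–THF, 70 °C; then HCl in EtOH, 50 °C
Reagents that add atoms: none
Why: Claisen condensation of the methyl ketone enolate with diethyl oxalate, then acid-catalysed cyclodehydration (the standard chromone-2-carboxylate synthesis), closes ring C of unit 1; dilute ethanolic acid should leave the 5-O-benzyl group in place.

Step 12
Reactants: 17 the chromone-2-carboxylate
Product: 18 5,7-bis(benzyloxy)-2-(hydroxymethyl)-4H-chromen-4-one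
Conditions: NaBH4, EtOH–THF, 0 °C
Reagents that add atoms: none
Why: Chemoselective borohydride reduction, known for chromone-2-carboxylates; the ester on the oxygen-bearing C2 is activated, whereas C4=O is a deactivated vinylogous ester carbonyl.

Step 13
Reactants: 18 the 2-(hydroxymethyl)chromone
Product: 19 5,7-bis(benzyloxy)-4-oxo-4H-chromene-2-carbaldehyde
Conditions: Dess–Martin periodinane, CH2Cl2, 0 °C → rt
Reagents that add atoms: none
Why: Dess–Martin oxidation; the neutral, water-free medium stops at the aldehyde and avoids hydration or ring opening of this electrophilic product.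

Step 14
Reactants: 19 the chromone-2-carbaldehyde
Product: 20 2-ethynyl-5,7-bis(benzyloxy)-4H-chromen-4-one
Conditions: Me3SiCHN2 (1.1 equiv), LiN(i-Pr)2 (1.1 equiv), THF, −78 °C; add 19; −78 → 0 °C; AcOH quench
Reagents that add atoms: (trimethylsilyl)diazomethane, C[Si](C)(C)C=[N+]=[N-]
Why: Colvin rearrangement (a Seyferth–Gilbert-type homologation): 1,2-addition to the aldehyde, Peterson-type loss of silanolate, loss of N2 and a 1,2-hydrogen shift give the terminal alkyne, and the aprotic cold medium avoids alcohol addition to the acceptor alkyne.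

Step 15
Reactants: 14 the 2-siloxy-3-aryl diene; 20 2-ethynyl-5,7-bis(benzyloxy)-4H-chromen-4-one
Product: 21 2-[4-(tert-butyldimethylsiloxy)-5-(U2)cyclohexa-1,4-dien-1-yl]-5,7-bis(benzyloxy)-4H-chromen-4-one
Conditions: 14 (1.5 equiv), BHT (cat.), toluene, sealed tube, 130 °C, Ar
Reagents that add atoms: none
Why: This is a thermal, concerted but asynchronous normal-electron-demand Diels–Alder reaction between the HOMO of the 2-siloxydiene and the LUMO of the acceptor alkyne; the closest known reaction type is the addition of 2-silyloxybutadienes to propiolates and ynones to give 1-siloxycyclohexa-1,4-dienes, a dienophile class of which 20 is a vinylogous member. Ring B of unit 1 is closed as a six-membered carbocycle by intermolecular (4+2) closure, with C5'–C6' leading and C1'–C2' following, C2'–C5' coming from 14 and C1' and C6' from 20. No stereocentre is created, since the reacting carbons end as CH2 groups or sp2 centres. The step needs para orientation: the largest HOMO coefficient lies on C5', the CH2 terminus of the silyl enol ether, and the largest LUMO coefficient on the unsubstituted alkyne carbon C6', the δ-carbon of the C4=O/C3=C2/C1'≡C6' chain, while the rival director, the aryl group on C3', is turned out of the diene plane by its two ortho substituents (7''-OBn and O1'') and contributes little. It also needs site selectivity for the alkyne over the two pyranone C2=C3 bonds, which holds because those bonds are trisubstituted and stabilised by the ring oxygen, whereas the terminal alkyne is sterically open. The substituents on C3' and C4' destabilise the s-trans rotamer enough for the s-cis form to be populated, and BHT with exclusion of acid and water protects the diene during heating.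

Step 16
Reactants: 21 the cyclohexa-1,4-diene silyl enol ether
Product: 22 2-[4-(tert-butyldimethylsiloxy)-3-(U2)phenyl]-5,7-bis(benzyloxy)-4H-chromen-4-one
Conditions: DDQ (1.1 equiv), toluene, 0 °C → rt
Reagents that add atoms: none
Why: Dehydrogenative aromatisation; hydride abstraction from a doubly allylic CH2 and proton loss are driven by the gain of aromaticity and keep the O–Si bond, and one equivalent of DDQ at this temperature should not touch the unactivated aryl benzyl ethers.

Step 17
Reactants: 22 the aryl silyl ether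
Product: 23 2-[4-hydroxy-3-(U2)phenyl]-5,7-bis(benzyloxy)-4H-chromen-4-one
Conditions: n-Bu4NF, AcOH, THF, 0 °C
Reagents that add atoms: none
Why: Fluoride-induced cleavage of an aryl silyl ether; the acetic acid buffer keeps the medium from becoming basic enough to open the pyranone rings.

Step 18
Reactants: 23 the penta-O-benzyl biflavone phenol
Product: 24 target biflavone CNP0179340.0
Conditions: H2 (1 atm), 10% Pd/C, THF–MeOH, rt
Reagents that add atoms: none
Why: Catalytic hydrogenolysis of the five aryl benzyl ethers; the flavone C2=C3 bonds and the aryl methyl ether survive at one atmosphere, and the neutral medium excludes a Wessely–Moser shift of the aryl group from C8'' to C6''.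

Compound list
1 | 2',4',6'-trihydroxyacetophenone | CC(=O)c1c(O)cc(O)cc1O | starting material
2 | 2-hydroxy-4,6-bis(benzyloxy)acetophenone | CC(=O)c1c(O)cc(OCc2ccccc2)cc1OCc1ccccc1 | intermediate
3 | allyl bromide | C=CCBr | starting material
4 | 2-(allyloxy)-4,6-bis(benzyloxy)acetophenone | CC(=O)c1c(OCC=C)cc(OCc2ccccc2)cc1OCc1ccccc1 | intermediate
5 | 3-allyl-2-hydroxy-4,6-bis(benzyloxy)acetophenone | CC(=O)c1c(O)c(CC=C)c(OCc2ccccc2)cc1OCc1ccccc1 | intermediate
6 | vanillic acid | COc1cc(C(=O)O)ccc1O | starting material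
7 | 4-(benzyloxy)-3-methoxybenzoic acid | COc1cc(C(=O)O)ccc1OCc1ccccc1 | intermediate
8 | 4-(benzyloxy)-3-methoxybenzoyl chloride | COc1cc(C(=O)Cl)ccc1OCc1ccccc1 | intermediate
9 | 1-[3-allyl-4,6-bis(benzyloxy)-2-hydroxyphenyl]-3-[4-(benzyloxy)-3-methoxyphenyl]propane-1,3-dione | COc1cc(C(=O)CC(=O)c2c(O)c(CC=C)c(OCc3ccccc3)cc2OCc2ccccc2)ccc1OCc1ccccc1 | intermediate
10 | 8-allyl-5,7-bis(benzyloxy)-2-[4-(benzyloxy)-3-methoxyphenyl]-4H-chromen-4-one | C=CCc1c(OCc2ccccc2)cc(OCc2ccccc2)c2c(=O)cc(-c3ccc(OCc4ccccc4)c(OC)c3)oc12 | intermediate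
11 | 5,7-bis(benzyloxy)-2-[4-(benzyloxy)-3-methoxyphenyl]-8-(2-oxopropyl)-4H-chromen-4-one | CC(=O)Cc1c(OCc2ccccc2)cc(OCc2ccccc2)c2c(=O)cc(-c3ccc(OCc4ccccc4)c(OC)c3)oc12 | intermediate
12 | Mannich base, 8-[1-(diisopropylamino)-3-oxobutan-2-yl] analogue of 11 (racemic) | CC(=O)C(CN(C(C)C)C(C)C)c1c(OCc2ccccc2)cc(OCc2ccccc2)c2c(=O)cc(-c3ccc(OCc4ccccc4)c(OC)c3)oc12 | intermediate (not isolated)
13 | 5,7-bis(benzyloxy)-2-[4-(benzyloxy)-3-methoxyphenyl]-8-(3-oxobut-1-en-2-yl)-4H-chromen-4-one | CC(=O)C(=C)c1c(OCc2ccccc2)cc(OCc2ccccc2)c2c(=O)cc(-c3ccc(OCc4ccccc4)c(OC)c3)oc12 | intermediate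
14 | 8-[3-(tert-butyldimethylsiloxy)buta-1,3-dien-2-yl]-5,7-bis(benzyloxy)-2-[4-(benzyloxy)-3-methoxyphenyl]-4H-chromen-4-one | C=C(O[Si](C)(C)C(C)(C)C)C(=C)c1c(OCc2ccccc2)cc(OCc2ccccc2)c2c(=O)cc(-c3ccc(OCc4ccccc4)c(OC)c3)oc12 | intermediate
15 | diethyl oxalate | CCOC(=O)C(=O)OCC | starting material
16 | ethyl 4-[2,4-bis(benzyloxy)-6-hydroxyphenyl]-2,4-dioxobutanoate | CCOC(=O)C(=O)CC(=O)c1c(O)cc(OCc2ccccc2)cc1OCc1ccccc1 | intermediate (not isolated)
17 | ethyl 5,7-bis(benzyloxy)-4-oxo-4H-chromene-2-carboxylate | CCOC(=O)c1cc(=O)c2c(OCc3ccccc3)cc(OCc3ccccc3)cc2o1 | intermediate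
18 | 5,7-bis(benzyloxy)-2-(hydroxymethyl)-4H-chromen-4-one | OCc1cc(=O)c2c(OCc3ccccc3)cc(OCc3ccccc3)cc2o1 | intermediate
19 | 5,7-bis(benzyloxy)-4-oxo-4H-chromene-2-carbaldehyde | O=Cc1cc(=O)c2c(OCc3ccccc3)cc(OCc3ccccc3)cc2o1 | intermediate
20 | 2-ethynyl-5,7-bis(benzyloxy)-4H-chromen-4-one | C#Cc1cc(=O)c2c(OCc3ccccc3)cc(OCc3ccccc3)cc2o1 | intermediate
21 | 2-[4-(tert-butyldimethylsiloxy)-5-(U2)cyclohexa-1,4-dien-1-yl]-5,7-bis(benzyloxy)-4H-chromen-4-one | CC(C)(C)[Si](C)(C)OC1=C(c2c(OCc3ccccc3)cc(OCc3ccccc3)c3c(=O)cc(-c4ccc(OCc5ccccc5)c(OC)c4)oc23)CC(c2cc(=O)c3c(OCc4ccccc4)cc(OCc4ccccc4)cc3o2)=CC1 | intermediate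
22 | 2-[4-(tert-butyldimethylsiloxy)-3-(U2)phenyl]-5,7-bis(benzyloxy)-4H-chromen-4-one | CC(C)(C)[Si](C)(C)Oc1ccc(-c2cc(=O)c3c(OCc4ccccc4)cc(OCc4ccccc4)cc3o2)cc1-c1c(OCc2ccccc2)cc(OCc2ccccc2)c2c(=O)cc(-c3ccc(OCc4ccccc4)c(OC)c3)oc12 | intermediate
23 | 2-[4-hydroxy-3-(U2)phenyl]-5,7-bis(benzyloxy)-4H-chromen-4-one | Oc1ccc(-c2cc(=O)c3c(OCc4ccccc4)cc(OCc4ccccc4)cc3o2)cc1-c1c(OCc2ccccc2)cc(OCc2ccccc2)c2c(=O)cc(-c3ccc(OCc4ccccc4)c(OC)c3)oc12 | intermediate
24 | CNP0179340.0, 8-[5-(5,7-dihydroxy-4-oxo-4H-chromen-2-yl)-2-hydroxyphenyl]-5,7-dihydroxy-2-(4-hydroxy-3-methoxyphenyl)-4H-chromen-4-one | COc1cc(-c2cc(=O)c3c(O)cc(O)c(-c4cc(-c5cc(=O)c6c(O)cc(O)cc6o5)ccc4O)c3o2)ccc1O | target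

Total step count: 18. Longest linear sequence: 12 steps (1, 2, 3, 6, 7, 8, 9, 10, 15, 16, 17, 18).

Steps most likely to fail

1. Step 15.
- What may go wrong: the alkyne is activated only through the vinylogous carbonyl, so cycloaddition may be slower than thermal oligomerisation or adventitious hydrolysis of the diene. The para orientation may also erode at the temperature required.
- Fallback (sets out from 14, comes back at 22): ring B is still made by cycloaddition, but with a dienophile of the established class, and ring C of unit 1 is built afterwards.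
- Diene 14 is heated with methyl propiolate (toluene, 110 °C) to give methyl 4-(tert-butyldimethylsiloxy)-5-(U2)cyclohexa-1,4-diene-1-carboxylate F1.
- DDQ converts it into methyl 4-(tert-butyldimethylsiloxy)-3-(U2)benzoate F2.
- Crossed Claisen condensation of F2 with the dianion of acetophenone 2 (LiN(SiMe3)2, THF) gives 1-[2,4-bis(benzyloxy)-6-hydroxyphenyl]-3-[4-(tert-butyldimethylsiloxy)-3-(U2)phenyl]propane-1,3-dione F3.
- Cyclodehydration (NaOAc, AcOH) then gives 22. Any material that loses silicon on the way is 23, the next compound of the route.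

2. Step 14.
- What may go wrong: the lithiated diazo reagent may add to C2 of the pyranone with ring opening, or may undergo dipolar cycloaddition to the acceptor alkyne as it forms.
- Fallback (sets out from 19, comes back at 20): Corey–Fuchs-type dibromo-olefination (CBr4, PPh3, CH2Cl2, 0 °C) gives 5,7-bis(benzyloxy)-2-(2,2-dibromovinyl)-4H-chromen-4-one F4.
- Selective hydrogenolysis of the more exposed C–Br bond with Bu3SnH and the zerovalent palladium complex Pd(PPh3)4 gives 5,7-bis(benzyloxy)-2-[(Z)-2-bromovinyl]-4H-chromen-4-one F5.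
- Anti elimination of HBr with DBU (THF, rt) gives 20. No diazo compound or strong nucleophile is involved.

3. Step 9.
- What may go wrong: aminomethylation at the crowded benzylic carbon may be slow, so that attack on the methyl side or Michael addition of unreacted ketone to the enone competes.
- Fallback (sets out from 11, comes back at 13): the carbon is introduced under enolate control, where the benzylic C–H is by far the more acidic.
- Base-catalysed aldol addition to formaldehyde (aq. CH2O, K2CO3 cat., THF, rt) gives 5,7-bis(benzyloxy)-2-[4-(benzyloxy)-3-methoxyphenyl]-8-(1-hydroxy-3-oxobutan-2-yl)-4H-chromen-4-one F6 (racemic).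
- MsCl and Et3N (CH2Cl2, 0 °C → rt) convert it into the methanesulfonate of that alcohol F7, which undergoes E1cB elimination in the same flask to give 13.

Further compounds
F1 | step 15 | methyl 4-(tert-butyldimethylsiloxy)-5-(U2)cyclohexa-1,4-diene-1-carboxylate | COC(=O)C1=CCC(O[Si](C)(C)C(C)(C)C)=C(c2c(OCc3ccccc3)cc(OCc3ccccc3)c3c(=O)cc(-c4ccc(OCc5ccccc5)c(OC)c4)oc23)C1
F2 | step 15 | methyl 4-(tert-butyldimethylsiloxy)-3-(U2)benzoate | COC(=O)c1ccc(O[Si](C)(C)C(C)(C)C)c(-c2c(OCc3ccccc3)cc(OCc3ccccc3)c3c(=O)cc(-c4ccc(OCc5ccccc5)c(OC)c4)oc23)c1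
F3 | step 15 | 1-[2,4-bis(benzyloxy)-6-hydroxyphenyl]-3-[4-(tert-butyldimethylsiloxy)-3-(U2)phenyl]propane-1,3-dione | O=C(CC(=O)c1c(O)cc(OCc2ccccc2)cc1OCc1ccccc1)c1ccc(O[Si](C)(C)C(C)(C)C)c(-c2c(OCc3ccccc3)cc(OCc3ccccc3)c3c(=O)cc(-c4ccc(OCc5ccccc5)c(OC)c4)oc23)c1
F4 | step 14 | 5,7-bis(benzyloxy)-2-(2,2-dibromovinyl)-4H-chromen-4-one | BrC(Br)=Cc1cc(=O)c2c(OCc3ccccc3)cc(OCc3ccccc3)cc2o1
F5 | step 14 | 5,7-bis(benzyloxy)-2-[(Z)-2-bromovinyl]-4H-chromen-4-one | Br/C=C\c1cc(=O)c2c(OCc3ccccc3)cc(OCc3ccccc3)cc2o1
F6 | step 9 | 5,7-bis(benzyloxy)-2-[4-(benzyloxy)-3-methoxyphenyl]-8-(1-hydroxy-3-oxobutan-2-yl)-4H-chromen-4-one (racemic) | CC(=O)C(CO)c1c(OCc2ccccc2)cc(OCc2ccccc2)c2c(=O)cc(-c3ccc(OCc4ccccc4)c(OC)c3)oc12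
F7 | step 9 | methanesulfonate of F6 (racemic) | CC(=O)C(COS(C)(=O)=O)c1c(OCc2ccccc2)cc(OCc2ccccc2)c2c(=O)cc(-c3ccc(OCc4ccccc4)c(OC)c3)oc12
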